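**Strategy**

The 7-oxabicyclo[2.2.1]heptane is unravelled to an open-chain aldehyde by cutting the ether bond O7–C1 (methyl-bearing bridgehead) and the ring bond C4–C3 (CH bridgehead to the gem-dimethyl carbon). The key step exploits that O7 sits on C4, a former aldehyde carbon, next to C3 and 1,4 to C1 across the six-membered carbocycle. A tertiary C3 radical, released from a nitro group, adds to the aldehyde, and the resulting alkoxy radical closes onto a C1 exocyclic methylene, whose CH2 becomes the bridgehead methyl. One operation thus closes both rings; the single stereocentre of the precursor (C2), set by iminium catalysis, steers the rest. The arene is attached late by carboalumination/coupling.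

Key step: step 5

Remark: the target SMILES is read as the (1R,2S,4S)-bicycle with the side chain exo (syn to the oxygen bridge) and a 2E alkene. Locants C1–C4 and O7 refer to the oxabicycle (C1 methyl-bearing bridgehead, C2 side-chain carbon, C3 gem-dimethyl carbon, C4 CH bridgehead). Compound 1 is used as its commercial THF solution.

**Route**

Step 1
Reactants: 1 [2-(1,3-dioxolan-2-yl)ethyl]magnesium bromide; 2 (E)-3-(dimethylamino)prop-2-enal
Product: 4 (E)-5-(1,3-dioxolan-2-yl)pent-2-enal, via magnesium alkoxide adduct 3 (not isolated)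
Conditions: THF, −30 → 0 °C; then 1 M aq. HCl, 0 °C, 10 min
Reagents that add atoms: water, O
Why: The Grignard reagent adds 1,2 to the carbonyl of the vinylogous formamide, and cold aqueous acid then expels hydroxide and dimethylamine to unveil the conjugated E-enal (vinylogous Bouveault aldehyde synthesis), too briefly to open the dioxolane.

Step 2
Reactants: 4 (E)-5-(1,3-dioxolan-2-yl)pent-2-enal; 5 2-nitropropane
Product: 6 (R)-3-[2-(1,3-dioxolan-2-yl)ethyl]-4-methyl-4-nitropentanal
Conditions: (S)-α,α-diphenylprolinol trimethylsilyl ether (20 mol%), PhCO2H (20 mol%), 5 (5 equiv), MeOH, rt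
Reagents that add atoms: none
Why: Iminium-ion catalysed asymmetric Michael addition of a nitroalkane: the E-iminium ion of 4 is shielded on one face by the diphenyl(silyloxy)methyl group of the (S)-catalyst, so the nitronate adds to the β-carbon from the open face and sets the (R) centre that becomes C2 of the bicycle.

Step 3
Reactants: 6 (R)-3-[2-(1,3-dioxolan-2-yl)ethyl]-4-methyl-4-nitropentanal
Product: 9 (R)-3-[2-(1,3-dioxolan-2-yl)ethyl]-4-methyl-2-methylidene-4-nitropentan-1-ol, via Mannich base 7 (not isolated), via α-methylene aldehyde 8 (not isolated)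
Conditions: Eschenmoser's salt (1.5 equiv), Et3N (2 equiv), CH2Cl2, rt; then MeOH, CeCl3·7H2O, NaBH4, −20 °C
Reagents that add atoms: N,N-dimethylmethyleneiminium iodide (Eschenmoser's salt), C=[N+](C)C.[I-]
Why: Mannich reaction at the only enolisable carbon and E1cB loss of dimethylamine (Eschenmoser methylenation) give the α-methylene aldehyde, and Luche 1,2-reduction in the same flask avoids handling this Michael acceptor; the stereocentre carries no acidic hydrogen and is untouched.

Step 4
Reactants: 9 (R)-3-[2-(1,3-dioxolan-2-yl)ethyl]-4-methyl-2-methylidene-4-nitropentan-1-ol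
Product: 11 (5R)-5-[2-(1,3-dioxolan-2-yl)ethyl]-6-methyl-4-methylidene-6-nitroheptanal, via allyl vinyl ether 10 (not isolated)
Conditions: vinyl acetate (2 equiv), [IrCl(cod)]2 (1 mol%), Na2CO3, PhMe, 100 °C; then 140 °C, sealed tube
Reagents that add atoms: vinyl acetate, C=COC(C)=O
Why: Iridium-catalysed vinyl transfer to the primary allylic alcohol followed by thermal [3,3]-sigmatropic Claisen rearrangement transposes the allyl unit, so the former carbinol carbon becomes the exocyclic methylene and the chain gains the CH2CH2CHO arm; no stereocentre is formed.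

Step 5
Reactants: 11 (5R)-5-[2-(1,3-dioxolan-2-yl)ethyl]-6-methyl-4-methylidene-6-nitroheptanal
Product: 12 2-{2-[(1R,2S,4S)-1,3,3-trimethyl-7-oxabicyclo[2.2.1]heptan-2-yl]ethyl}-1,3-dioxolane
Conditions: Bu3SnH (1.5 equiv, syringe pump, 8 h), 1,1'-azobis(cyclohexanecarbonitrile) (0.2 equiv), PhMe (5 mM), 110 °C
Reagents that add atoms: none
Why: Proposed new method: the tributylstannyl radical adds to the nitro group and C–N homolysis releases the tertiary radical at the future C3, which adds 6-exo-trig to the aldehyde carbon (closing the carbocycle through the C3–C4 bond); the alkoxy radical so formed adds 5-exo-trig across the ring to the inner carbon of the 1,1-disubstituted alkene (closing the oxygen bridge through the O7–C1 bond), and the primary radical is reduced by Bu3SnH to the bridgehead methyl. The closest known reaction types are the tin hydride denitration/cyclisation of tertiary nitroalkanes, the 6-exo cyclisation of alkyl radicals onto aldehydes and the 5-exo cyclisation of 4-pentenyloxy radicals; joining them in one chain with a transannular ether closure is the new element. Addition to the aldehyde is reversible (β-scission), so the outcome is decided in the ether closure, where the boat-like transition state with the C2 side chain exo (pseudo-equatorial, cis to oxygen) should be preferred over the endo one; this sets C4 (S) from the existing C2 stereocentre. C1 (R) follows by necessity, because the oxygen can only reach the alkene face on its own side of the ring. The step needs cyclisation to outrun reduction of the tertiary radical, which slow addition and high dilution secure, and it needs the absence of other radical acceptors, which the saturated acetal side chain secures; the inner alkene carbon is the one held next to the oxygen, and 5-exo attack is the kinetic norm for alkoxy radicals.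

Step 6
Reactants: 12 2-{2-[(1R,2S,4S)-1,3,3-trimethyl-7-oxabicyclo[2.2.1]heptan-2-yl]ethyl}-1,3-dioxolane
Product: 13 3-[(1R,2S,4S)-1,3,3-trimethyl-7-oxabicyclo[2.2.1]heptan-2-yl]propanal
Conditions: AcOH/H2O/THF (3:1:1), 50 °C
Reagents that add atoms: water, O
Why: Acid-catalysed hydrolysis of the dioxolane frees the aldehyde, while the saturated tertiary ether bridge should stay closed in warm dilute acetic acid.

Step 7
Reactants: 13 3-[(1R,2S,4S)-1,3,3-trimethyl-7-oxabicyclo[2.2.1]heptan-2-yl]propanal
Product: 14 (1R,2S,4S)-2-(but-3-yn-1-yl)-1,3,3-trimethyl-7-oxabicyclo[2.2.1]heptane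
Conditions: dimethyl (1-diazo-2-oxopropyl)phosphonate, K2CO3, MeOH, 0 °C → rt
Reagents that add atoms: dimethyl (1-diazo-2-oxopropyl)phosphonate, CC(=O)C(=[N+]=[N-])P(=O)(OC)OC
Why: Seyferth–Gilbert homologation in its Ohira–Bestmann form turns the aldehyde into the terminal alkyne under mild carbonate base; the stereocentres are remote from the reacting carbon.

Step 8
Reactants: 15 methyl 4-hydroxy-3-methylbenzoate
Product: 16 methyl 4-[(tert-butyldimethylsilyl)oxy]-3-methylbenzoate
Conditions: TBSCl, imidazole, DMF, rt
Reagents that add atoms: tert-butyldimethylsilyl chloride, CC(C)(C)[Si](C)(C)Cl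
Why: Routine silylation of the phenol gives an aryl silyl ether that should withstand radical bromination and organoaluminium reagents and is cleaved by hydroxide in the last step.

Step 9
Reactants: 16 methyl 4-[(tert-butyldimethylsilyl)oxy]-3-methylbenzoate
Product: 17 methyl 3-(bromomethyl)-4-[(tert-butyldimethylsilyl)oxy]benzoate
Conditions: NBS (1.05 equiv), AIBN (5 mol%), PhCF3, 85 °C
Reagents that add atoms: N-bromosuccinimide, O=C1CCC(=O)N1Br
Why: Wohl–Ziegler radical bromination selects the benzylic methyl group, the ester-deactivated ring being slow in ionic bromination under these non-polar conditions.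

Step 10
Reactants: 14 (1R,2S,4S)-2-(but-3-yn-1-yl)-1,3,3-trimethyl-7-oxabicyclo[2.2.1]heptane; 17 methyl 3-(bromomethyl)-4-[(tert-butyldimethylsilyl)oxy]benzoate
Product: 19 methyl 4-[(tert-butyldimethylsilyl)oxy]-3-{(2E)-3-methyl-5-[(1R,2S,4S)-1,3,3-trimethyl-7-oxabicyclo[2.2.1]heptan-2-yl]pent-2-en-1-yl}benzoate, via alkenylalane 18 (not isolated)
Conditions: Me3Al (2 equiv), Cp2ZrCl2 (20 mol%), (CH2Cl)2, rt; evaporate excess Me3Al; then 17, Pd(PPh3)4 (5 mol%), THF, rt
Reagents that add atoms: trimethylaluminium, C[Al](C)C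
Why: Zirconium-catalysed syn-carboalumination of the terminal alkyne (Negishi carboalumination) puts methyl on the inner and aluminium on the terminal carbon, and palladium-catalysed cross-coupling of the alkenylalane with the benzylic bromide occurs with retention, which fixes the E geometry of the trisubstituted alkene.

Step 11
Reactants: 19 methyl 4-[(tert-butyldimethylsilyl)oxy]-3-{(2E)-3-methyl-5-[(1R,2S,4S)-1,3,3-trimethyl-7-oxabicyclo[2.2.1]heptan-2-yl]pent-2-en-1-yl}benzoate
Product: 20 4-hydroxy-3-{(2E)-3-methyl-5-[(1R,2S,4S)-1,3,3-trimethyl-7-oxabicyclo[2.2.1]heptan-2-yl]pent-2-en-1-yl}benzoic acid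
Conditions: LiOH·H2O (6 equiv), THF/MeOH/H2O, 45 °C; then 1 M HCl to pH 3, 0 °C
Reagents that add atoms: lithium hydroxide, [Li+].[OH-]
Why: Hydroxide saponifies the methyl ester and cleaves the aryl silyl ether in one basic operation, and mild acidification gives the hydroxy acid without exposing the alkene and the ether bridge to strong acid.

**Compound list**

1 | [2-(1,3-dioxolan-2-yl)ethyl]magnesium bromide | Br[Mg]CCC1OCCO1 | starting material
2 | (E)-3-(dimethylamino)prop-2-enal | CN(C)/C=C/C=O | starting material
3 | bromomagnesium alkoxide of (E)-1-(dimethylamino)-5-(1,3-dioxolan-2-yl)pent-1-en-3-ol (racemic) | CN(C)/C=C/C(CCC1OCCO1)O[Mg]Br | intermediate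
4 | (E)-5-(1,3-dioxolan-2-yl)pent-2-enal | O=C/C=C/CCC1OCCO1 | intermediate
5 | 2-nitropropane | CC(C)[N+](=O)[O-] | starting material
6 | (R)-3-[2-(1,3-dioxolan-2-yl)ethyl]-4-methyl-4-nitropentanal | C1(CC[C@H](CC=O)C(C)(C)[N+](=O)[O-])OCCO1 | intermediate
7 | (3R)-2-[(dimethylamino)methyl]-3-[2-(1,3-dioxolan-2-yl)ethyl]-4-methyl-4-nitropentanal (Mannich base, both C2 epimers) | C1(CC[C@H](C(CN(C)C)C=O)C(C)(C)[N+](=O)[O-])OCCO1 | intermediate
8 | (R)-3-[2-(1,3-dioxolan-2-yl)ethyl]-4-methyl-2-methylidene-4-nitropentanal | C1(CC[C@H](C(=C)C=O)C(C)(C)[N+](=O)[O-])OCCO1 | intermediate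
9 | (R)-3-[2-(1,3-dioxolan-2-yl)ethyl]-4-methyl-2-methylidene-4-nitropentan-1-ol | C1(CC[C@H](C(=C)CO)C(C)(C)[N+](=O)[O-])OCCO1 | intermediate
10 | 2-[(3R)-4-[(ethenyloxy)methyl]-3-(2-nitropropan-2-yl)pent-4-en-1-yl]-1,3-dioxolane | C1(CC[C@H](C(=C)COC=C)C(C)(C)[N+](=O)[O-])OCCO1 | intermediate
11 | (5R)-5-[2-(1,3-dioxolan-2-yl)ethyl]-6-methyl-4-methylidene-6-nitroheptanal | C1(CC[C@H](C(=C)CCC=O)C(C)(C)[N+](=O)[O-])OCCO1 | intermediate
12 | 2-{2-[(1R,2S,4S)-1,3,3-trimethyl-7-oxabicyclo[2.2.1]heptan-2-yl]ethyl}-1,3-dioxolane | C1(CC[C@H]2C(C)(C)[C@@H]3CC[C@@]2(C)O3)OCCO1 | intermediate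
13 | 3-[(1R,2S,4S)-1,3,3-trimethyl-7-oxabicyclo[2.2.1]heptan-2-yl]propanal | O=CCC[C@H]1C(C)(C)[C@@H]2CC[C@@]1(C)O2 | intermediate
14 | (1R,2S,4S)-2-(but-3-yn-1-yl)-1,3,3-trimethyl-7-oxabicyclo[2.2.1]heptane | C#CCC[C@H]1C(C)(C)[C@@H]2CC[C@@]1(C)O2 | intermediate
15 | methyl 4-hydroxy-3-methylbenzoate | COC(=O)c1ccc(O)c(C)c1 | starting material
16 | methyl 4-[(tert-butyldimethylsilyl)oxy]-3-methylbenzoate | COC(=O)c1ccc(O[Si](C)(C)C(C)(C)C)c(C)c1 | intermediate
17 | methyl 3-(bromomethyl)-4-[(tert-butyldimethylsilyl)oxy]benzoate | COC(=O)c1ccc(O[Si](C)(C)C(C)(C)C)c(CBr)c1 | intermediate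
18 | dimethyl{(1E)-2-methyl-4-[(1R,2S,4S)-1,3,3-trimethyl-7-oxabicyclo[2.2.1]heptan-2-yl]but-1-en-1-yl}alumane | C/C(=C\[Al](C)C)CC[C@H]1C(C)(C)[C@@H]2CC[C@@]1(C)O2 | intermediate
19 | methyl 4-[(tert-butyldimethylsilyl)oxy]-3-{(2E)-3-methyl-5-[(1R,2S,4S)-1,3,3-trimethyl-7-oxabicyclo[2.2.1]heptan-2-yl]pent-2-en-1-yl}benzoate | C/C(=C\Cc1cc(C(=O)OC)ccc1O[Si](C)(C)C(C)(C)C)CC[C@H]1C(C)(C)[C@@H]2CC[C@@]1(C)O2 | intermediate
20 | 4-hydroxy-3-{(2E)-3-methyl-5-[(1R,2S,4S)-1,3,3-trimethyl-7-oxabicyclo[2.2.1]heptan-2-yl]pent-2-en-1-yl}benzoic acid | C/C(=C\Cc1cc(C(=O)O)ccc1O)CC[C@H]1C(C)(C)[C@@H]2CC[C@@]1(C)O2 | target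

**Count and risks**

Total step count: 11. Longest linear sequence: 9 steps (steps 1–7, 10, 11); the arene branch is steps 8 and 9.

Steps most likely to fail:

1. Step 5 (proposed new method). The alkoxy radical may be quenched by hydrogen transfer, or may fragment by β-scission (back to the tertiary radical or to a ring-opened primary radical), faster than it closes across the ring. The tertiary radical may also be reduced, or may scramble the side-chain stereocentre by reversible 1,2-vinyl migration, before it adds to the aldehyde. The fallback sets out from 11 and uses known chemistry in two stages. The radical step is run as a plain reductive 6-exo cyclisation onto the aldehyde (Bu3SnH 0.05 M in one portion, AIBN, benzene, 80 °C), in which the stannane deliberately traps the alkoxy radical, to give the cis-cyclohexanol (1S,3R)-3-[2-(1,3-dioxolan-2-yl)ethyl]-2,2-dimethyl-4-methylidenecyclohexan-1-ol F1. The ether bridge is then closed by ionic chemistry: acid-catalysed Markovnikov transannular hydroalkoxylation of the exocyclic alkene (TsOH cat., CH2Cl2, rt), the reaction type that turns terpinen-4-ol into 1,4-cineole. The route is rejoined at 12.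

2. Step 2. Conjugate addition of the hindered secondary nitronate may be slow, so that retro-Michael reaction and background addition erode facial selectivity. The fallback sets out from 1 and sets the stereocentre by allylic alkylation instead. Formylation of 1 with DMF gives 3-(1,3-dioxolan-2-yl)propanal F2. Morita–Baylis–Hillman reaction with methyl acrylate (DABCO) gives racemic methyl 2-[3-(1,3-dioxolan-2-yl)-1-hydroxypropyl]prop-2-enoate F3, and Boc2O/DMAP gives the carbonate methyl 2-[1-[(tert-butoxycarbonyl)oxy]-3-(1,3-dioxolan-2-yl)propyl]prop-2-enoate F4. Cinchona-alkaloid Lewis-base catalysed SN2'–SN2' allylic alkylation with 2-nitropropane 5 ((DHQD)2PHAL or its pseudo-enantiomer, whichever delivers the R product) gives methyl (3R)-3-[2-(1,3-dioxolan-2-yl)ethyl]-4-methyl-2-methylidene-4-nitropentanoate F5, in which the stereocentre and the 2-methylene unit are set together. Reduction with i-Bu2AlH (CH2Cl2, −78 °C) rejoins the route at 9, so steps 2 and 3 are bypassed.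

3. Step 10. In the coupling stage, methyl may transfer from aluminium in place of the alkenyl group, and aluminium reagents may attack the benzoate ester. The fallback sets out from 14 and reverses the polarity of the coupling. After the same carboalumination the alkenylalane is quenched with I2 (THF, −30 °C) to give (1R,2S,4S)-2-[(3E)-4-iodo-3-methylbut-3-en-1-yl]-1,3,3-trimethyl-7-oxabicyclo[2.2.1]heptane F6. Bromide 17 is converted with zinc dust/LiCl (THF) into the ester-tolerant {[2-[(tert-butyldimethylsilyl)oxy]-5-(methoxycarbonyl)phenyl]methyl}zinc bromide F7. Pd(PPh3)4-catalysed Negishi coupling of F6 with F7 (THF, rt) rejoins the route at 19.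

**Further compounds**

F1 | step 5 | (1S,3R)-3-[2-(1,3-dioxolan-2-yl)ethyl]-2,2-dimethyl-4-methylidenecyclohexan-1-ol | C1(CC[C@H]2C(C)(C)[C@@H](O)CCC2=C)OCCO1
F2 | step 2 | 3-(1,3-dioxolan-2-yl)propanal | O=CCCC1OCCO1
F3 | step 2 | methyl 2-[3-(1,3-dioxolan-2-yl)-1-hydroxypropyl]prop-2-enoate (racemic) | C=C(C(=O)OC)C(O)CCC1OCCO1
F4 | step 2 | methyl 2-[1-[(tert-butoxycarbonyl)oxy]-3-(1,3-dioxolan-2-yl)propyl]prop-2-enoate (racemic) | C=C(C(=O)OC)C(OC(=O)OC(C)(C)C)CCC1OCCO1
F5 | step 2 | methyl (3R)-3-[2-(1,3-dioxolan-2-yl)ethyl]-4-methyl-2-methylidene-4-nitropentanoate | C1(CC[C@H](C(=C)C(=O)OC)C(C)(C)[N+](=O)[O-])OCCO1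
F6 | step 10 | (1R,2S,4S)-2-[(3E)-4-iodo-3-methylbut-3-en-1-yl]-1,3,3-trimethyl-7-oxabicyclo[2.2.1]heptane | C/C(=C\I)CC[C@H]1C(C)(C)[C@@H]2CC[C@@]1(C)O2
F7 | step 10 | {[2-[(tert-butyldimethylsilyl)oxy]-5-(methoxycarbonyl)phenyl]methyl}zinc bromide | COC(=O)c1ccc(O[Si](C)(C)C(C)(C)C)c(C[Zn]Br)c1
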